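## Analysis of the target

Target 20 is an achiral diaryl ether made of two pentasubstituted benzene rings and no other ring. Ring A, numbered from its carbinol carbon, carries CH2OH at C1, Br at C2, the ether oxygen at C3, OH at C4, Br at C5 and H at C6. Ring B, numbered the same way, carries CH2OH at C1′, the ether oxygen at C2′, OH at C3′ and C4′, Br at C5′ and H at C6′. There is no stereocentre, and the ether axis, although flanked by four ortho substituents, is taken as freely rotating. Both carbinols sit para to a phenolic OH (C1/C4 and C1′/C4′), so they ionise easily to quinone methides. The ring B bromocatechol is easily oxidised, and three C–Br bonds exclude hydrogenolysis and strongly reducing conditions. The ether links two carbons that each have two ortho neighbours, which is unfavourable for substitution or coupling at an aromatic carbon. The C2 bromine lies meta to the C4 hydroxyl, between the carbinol carbon and the ether carbon, where electrophilic bromination cannot be relied on. The strategy rests on the C2–C3–C4 segment of ring A: C3 sits between an oxygenated C4 and a C2 whose bromine can stand in for oxygen, with the carbinol carbon on C1. That is the pattern of a 3-aryloxy-2,4-dioxocyclohexane-1-carboxylate in which C3 is the carbon between two carbonyl groups.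

## Retrosynthetic reasoning

**20 to 19.** No skeletal bond is cut. The C4 phenol is masked as an acetal, the ring B catechol as a ketal and the ring B carbinol as a silyl ether, all acid-labile. One hydrolysis then ends the route, and the sensitive p-hydroxybenzyl alcohols exist only in the last flask.

**19 to 18.** The ring A carbinol is traced to a methyl ester on C1. That ester is the acyl acceptor that closed ring A and the group that later tells the two phenols apart, so it is reduced only after both jobs are done.

**18 to 17 to 16.** The C2–Br bond is cut back to a C2–O bond. C2 is meta to the C4 oxygen and cannot be brominated directly, but the ring construction delivers it as a phenol next to the ester. The forward steps sulfonylate that phenol to triflate 17 and exchange the triflate for bromide without consuming the two C–Br bonds already present.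

**16 to 15.** The two phenols of 15 are distinguished. The C2 hydroxyl is held in a hydrogen bond to the ester carbonyl, while the C4 hydroxyl is free and more acidic (para to the ester, ortho to bromine). A small alkylating agent should therefore cap O4 alone.

**15 to 14.** The C5–Br bond is cut at the stage where ring A is a free resorcinol. C5 is then ortho to one hydroxyl and para to the other, while the single open position of ring B is flanked on both sides and carries no free hydroxyl.

**14 to 11.** The aromatic ring is traced to cyclohexane-1,3-dione 11 by adding back two hydrogens at C5 and C6. The forward step must remove them without acid, which the ketal and silyl ether would not survive, and without functionalising C3.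

**11 to 8 and 9.** This is the key disconnection: bonds C1–C6 and C2–C3 of ring A are cut. It turns the hindered diaryl ether bond at C3 into an ordinary aryl alkyl ether on a CH2 group α to a ketone. It also places the C2 and C4 oxygens and the C1 carboxyl carbon with no regiochemical choice, and it leaves ring B untouched. The forward reaction must add malonate 9 to enone 8 once, then close the ring through the aryloxy-bearing carbon.

**8 to 7 to 6 to 5.** The vinyl–carbonyl bond of 8 is cut to Weinreb amide 7 and a vinyl organometallic. The silyl ether of 7 comes from alcohol 6 and this from aldehyde 5. The carbinol is carried as an ether, not an ester, so that ring B offers no acyl group to the carbanion of the key step.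

**5 to 3 and 4.** The O–CH2 bond is cut. This is the oxygen that ends up as the diaryl ether oxygen, and it is formed here by alkylating phenol 3 with bromoamide 4 at an sp3 carbon, the easiest possible way to make that bond.

**3 to 2 to 1.** The ketal is removed and then the bromine. Trihydroxy aldehyde 1 already holds every ring B carbon and oxygen. Bromination at C5′ is dictated by the 2- and 4-hydroxyls, and ketal formation across O3′/O4′ leaves the chelated 2-hydroxyl free for the alkylation.

## Alternatives that were turned down

**Alternative 1:** Xanthone ring expansion. The C4–O bond of ring A is traced to oxygen insertion into xanthone A1, in which the pyranone oxygen is the future ether oxygen and the carbonyl carbon the future ring B carbinol. In the forward step, CF3CO3H converts A1 into depsidone A2 by Baeyer–Villiger migration of the ring A carbon.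
- For: all three bromines and the full oxygen pattern are in place before the key step. No C–O to C–Br exchange is needed. Hydride opening of the lactone A2 would free the ring B carbinol and the C4 phenol together. On these points it is stronger than the chosen route.
- Against: a xanthone carbonyl is a doubly vinylogous ester and a poor acceptor for peracid. The choice of migrating aryl group rests only on an electronic bias set by the sulfonates, on a ring A that itself carries two bromines. The ring A carbinol arrives as a methyl group, so a late benzylic C–H oxidation next to aryl bromides is required. Removing the mesylates needs conditions harsher than anything in the chosen end-game.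
- Comparison: the chosen route forms the bonds of ring A with no migratory-aptitude question and carries both carbinol carbons at a carbonyl or alcohol level throughout.

**Alternative 2:** Ring B by cycloaddition. Ring B is cut at C2′–C3′ and C1′–C6′ into 3-methoxyfuran A3 and aryloxypropiolate A4. In the forward step a [4+2] addition followed by opening of the oxygen bridge gives diaryl ether A5 directly as a phenol.
- For: the ring is aromatic as soon as it forms, so no dehydrogenation is needed, and the sequence is short on paper. Here it is stronger than the chosen route.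
- Against: A4 is a push–pull ynol ether of a hindered bromophenol. Usual routes to aryl alkynyl ethers pass through organolithium bases that a C2–Br bond would not tolerate, and the donor oxygen on the alkyne lowers its dienophilicity in a cycloaddition that furans readily reverse. A5 lacks both the C5 and the C5′ bromine, and on ring B the free C3′ hydroxyl directs an electrophile para, to C6′, the wrong carbon. Two O-methyl groups must be cleaved by a strong Lewis acid in a molecule that will hold two ionisable benzylic alcohols.
- Comparison: the chosen route fixes the ring B bromine on the starting aldehyde and uses only acid-labile groups.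

**Alternative 3:** Ring B by formal [3+3] cyclisation. Ring B is cut at C2′–C1′ and C4′–C5′ into bis(silyl enol ether) A6, which carries ring A, and alkoxy enone ester A7. In the forward step TiCl4 joins them to give aromatic hydroxy ketone A8.
- For: cyclisations of this kind with aryloxy-substituted dienes are an established way to make hindered diaryl ethers. Ring A comes with both bromines, and no dehydrogenation or triflate exchange is needed. On the key bond-forming step it is at least as strong as the chosen route.
- Against: C4′ arrives as an acetyl group, so an aryl ketone to phenol oxidation next to a free phenol is needed. The ring B bromine is missing and must again be placed at C5′ against the para-directing C3′ hydroxyl. The ring A methyl ether must be cleaved late under Lewis acid. A6 must be made from a phenol flanked on both sides.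
- Comparison: the chosen route takes ring B with its three oxygens and its bromine from a commercial aldehyde and needs no oxidation-level correction on either ring.

Key step: step 7

Assumption: rotation about the diaryl ether bonds is free, so 20 has no stereo-element to control.

Notation: ArB = 7-bromo-5-({[tert-butyl(dimethyl)silyl]oxy}methyl)-2,2-dimethyl-1,3-benzodioxol-4-yl (protected ring B, bonded through C4); "ArB-oxy" is this group attached through oxygen.

Remark: 11, 12 and 13 are drawn as one enol tautomer; C1 of 11 is a racemic, freely epimerising centre.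

## Route

Step 1
Reactants: 1 2,3,4-trihydroxybenzaldehyde
Product: 2 5-bromo-2,3,4-trihydroxybenzaldehyde
Conditions: Br2 (1.0 equiv), AcOH, 15 °C
Reagents that add atoms: bromine, BrBr
Why: Electrophilic aromatic bromination; C5 is ortho to the 4-OH, para to the 2-OH and meta to the formyl group, whereas C6 is ortho to the deactivating formyl group, so one bromine should enter at C5.

Step 2
Reactants: 2 5-bromo-2,3,4-trihydroxybenzaldehyde
Product: 3 7-bromo-4-hydroxy-2,2-dimethyl-1,3-benzodioxole-5-carbaldehyde
Conditions: Me2C(OMe)2, p-TsOH·H2O (cat.), toluene, reflux, 4 Å sieves (MeOH removal)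
Reagents that add atoms: 2,2-dimethoxypropane, COC(C)(C)OC
Why: Acid-catalysed transketalisation under thermodynamic control; the 3,4-diol closes the dioxole while the 2-OH keeps its hydrogen bond to the formyl oxygen, so the ketal that leaves this chelate intact should prevail.

Step 3
Reactants: 3 7-bromo-4-hydroxy-2,2-dimethyl-1,3-benzodioxole-5-carbaldehyde; 4 2-bromo-N-methoxy-N-methylacetamide
Product: 5 2-[(7-bromo-5-formyl-2,2-dimethyl-1,3-benzodioxol-4-yl)oxy]-N-methoxy-N-methylacetamide
Conditions: K2CO3, DMF, rt to 40 °C
Reagents that add atoms: none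
Why: Williamson ether synthesis (SN2) of a salicylaldehyde-type phenoxide with a primary α-bromo amide; the mild base and low temperature should keep the aldol closure to a benzofuran from starting.

Step 4
Reactants: 5 2-[(7-bromo-5-formyl-2,2-dimethyl-1,3-benzodioxol-4-yl)oxy]-N-methoxy-N-methylacetamide
Product: 6 2-{[7-bromo-5-(hydroxymethyl)-2,2-dimethyl-1,3-benzodioxol-4-yl]oxy}-N-methoxy-N-methylacetamide
Conditions: NaBH4, MeOH–THF, 0 °C
Reagents that add atoms: none
Why: Chemoselective borohydride reduction of the aryl aldehyde; a Weinreb amide is not reduced by NaBH4 at 0 °C.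

Step 5
Reactants: 6 2-{[7-bromo-5-(hydroxymethyl)-2,2-dimethyl-1,3-benzodioxol-4-yl]oxy}-N-methoxy-N-methylacetamide
Product: 7 2-(ArB-oxy)-N-methoxy-N-methylacetamide
Conditions: TBSCl, imidazole, DMF, rt
Reagents that add atoms: tert-butyl(chloro)dimethylsilane, CC(C)(C)[Si](C)(C)Cl
Why: Silylation of a primary benzylic alcohol; an ether is chosen so that ring B offers no acyl acceptor in step 7, and it is stable to Grignard reagents and methoxide.

Step 6
Reactants: 7 2-(ArB-oxy)-N-methoxy-N-methylacetamide
Product: 8 1-(ArB-oxy)but-3-en-2-one
Conditions: CH2=CHMgBr (1.5 equiv), THF, –78 to 0 °C; inverse quench into cold 1 M HCl; used at once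
Reagents that add atoms: vinylmagnesium bromide, C=C[Mg]Br
Why: Weinreb ketone synthesis; the magnesium chelate of the tetrahedral adduct prevents a second addition, and the acidic inverse quench protonates the released N,O-dimethylhydroxylamine before it can add to the enone. The aryl bromide does not exchange with a vinyl Grignard reagent at this temperature.

Step 7
Reactants: 8 1-(ArB-oxy)but-3-en-2-one; 9 dimethyl propanedioate (dimethyl malonate)
Product: 11 methyl 3-(ArB-oxy)-4-hydroxy-2-oxocyclohex-3-ene-1-carboxylate, via Michael adduct 10 (not isolated)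
Conditions: 9 (1.5 equiv), NaOMe (2.7 equiv), MeOH–THF, 0 °C, slow addition of 8; then 65 °C; AcOH to pH 5
Reagents that add atoms: none
Why: Michael addition followed by an intramolecular Claisen (Dieckmann-type) condensation, the reaction type by which dimedone and dihydroresorcylates are made from an enone and a malonate. The sodium enolate of 9 adds 1,4 to 8 (bond C1–C6) to give 10; methoxide then equilibrates the ketone enolates of 10, and the α′-carbanion, acidified by the aryloxy group, attacks one ester of the malonate unit (bond C2–C3). Ring A closes in a 6-(enolexo)-exo-trig mode; the C5 enolate could only form a four-membered ring, and O-acylation gives an enol lactone that methoxide reopens. Loss of methoxide and irreversible deprotonation of the resulting 2-aryloxy-1,3-dione pull all equilibria to the enolate of 11, which mild acid sets free. The one stereocentre formed, C1, is not controlled: it lies between a ketone and an ester, epimerises freely and disappears in step 8. The step needs 1,4- over 1,2-addition (soft malonate anion), single over double Michael addition (enone added slowly to an excess of the malonate anion) and acylation by the malonate ester only; the last is secured because ring B carries its carbinol as a silyl ether and has no ester that would lead to a benzofuranone. The aryl bromide, the ketal and the alkyl silyl ether are inert to NaOMe in MeOH.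

Step 8
Reactants: 11 methyl 3-(ArB-oxy)-4-hydroxy-2-oxocyclohex-3-ene-1-carboxylate
Product: 14 methyl 3-(ArB-oxy)-2,4-dihydroxybenzoate, via C1 selenide 12 (not isolated), via selenoxide 13 (not isolated)
Conditions: LiN(i-Pr)2 (2.2 equiv), THF, –78 to –30 °C; PhSeBr (1.05 equiv), –78 °C; AcOH; then 30% H2O2, pyridine, CH2Cl2, 0 °C to rt
Reagents that add atoms: none
Why: α-Selenenylation of a β-dicarbonyl dianion and selenoxide syn-elimination, then tautomerisation of the cyclohexadienone to the phenol. The first equivalent of base ties C3 into the delocalised diketonate, so the selenium electrophile should be taken by the more basic ester-stabilised C1 carbanion, and the selenoxide eliminates towards C6–H under neutral conditions that spare the ketal and silyl ether. A selenide at C5 would aromatise in the same way; only C3, which has no β-hydrogen, must be avoided.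

Step 9
Reactants: 14 methyl 3-(ArB-oxy)-2,4-dihydroxybenzoate
Product: 15 methyl 5-bromo-3-(ArB-oxy)-2,4-dihydroxybenzoate
Conditions: NBS (1.0 equiv), MeCN, –20 to 0 °C
Reagents that add atoms: N-bromosuccinimide, O=C1CCC(=O)N1Br
Why: Electrophilic aromatic bromination; C5 is ortho to the 4-OH and para to the 2-OH of a resorcinol, while the only open position of ring B is flanked by CH2OSi and Br in a ring without free hydroxyl.

Step 10
Reactants: 15 methyl 5-bromo-3-(ArB-oxy)-2,4-dihydroxybenzoate
Product: 16 methyl 5-bromo-3-(ArB-oxy)-2-hydroxy-4-(methoxymethoxy)benzoate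
Conditions: MOMCl (1.1 equiv), i-Pr2NEt, CH2Cl2, 0 °C
Reagents that add atoms: chloromethyl methyl ether, COCCl
Why: Chemoselective O-alkylation; the 4-OH (para to the ester, ortho to Br) is the more acidic phenol and is not held in the hydrogen bond to the ester carbonyl, so the small electrophile should cap it alone.

Step 11
Reactants: 16 methyl 5-bromo-3-(ArB-oxy)-2-hydroxy-4-(methoxymethoxy)benzoate
Product: 17 methyl 5-bromo-3-(ArB-oxy)-4-(methoxymethoxy)-2-{[(trifluoromethyl)sulfonyl]oxy}benzoate
Conditions: Tf2O, pyridine, CH2Cl2, –20 to 0 °C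
Reagents that add atoms: trifluoromethanesulfonic anhydride, O=S(=O)(OS(=O)(=O)C(F)(F)F)C(F)(F)F
Why: O-Sulfonylation of the one remaining, chelated phenol, as for salicylate esters in general; pyridine buffers the acid so that the acetal, ketal and silyl ether should be kept.

Step 12
Reactants: 17 methyl 5-bromo-3-(ArB-oxy)-4-(methoxymethoxy)-2-{[(trifluoromethyl)sulfonyl]oxy}benzoate
Product: 18 methyl 2,5-dibromo-3-(ArB-oxy)-4-(methoxymethoxy)benzoate
Conditions: [Cp*Ru(MeCN)3]OTf (10 mol%), LiBr (3 equiv), 1,3-dimethylimidazolidin-2-one, 100 °C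
Reagents that add atoms: lithium bromide, [Li+].[Br-]
Why: Ruthenium-catalysed exchange of an aryl triflate for a halide: the C–OTf bond adds oxidatively to the Cp*Ru cation, bromide replaces triflate on the metal and the C–Br bond is formed by reductive elimination. Aryl bromides are the products of this catalysis, so the two C–Br bonds already present should pass through unchanged, and the ortho ester activates the C2–O bond.

Step 13
Reactants: 18 methyl 2,5-dibromo-3-(ArB-oxy)-4-(methoxymethoxy)benzoate
Product: 19 [2,5-dibromo-3-(ArB-oxy)-4-(methoxymethoxy)phenyl]methanol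
Conditions: i-Bu2AlH (3 equiv), CH2Cl2, –78 to 0 °C; aq. KNaC4H4O6
Reagents that add atoms: none
Why: Hydride reduction of the ester to the primary alcohol through the aldehyde; at low temperature i-Bu2AlH leaves aryl bromides, the acetal, the ketal and the silyl ether alone.

Step 14
Reactants: 19 [2,5-dibromo-3-(ArB-oxy)-4-(methoxymethoxy)phenyl]methanol
Product: 20 6-bromo-3-[2,5-dibromo-6-hydroxy-3-(hydroxymethyl)phenoxy]-4-(hydroxymethyl)benzene-1,2-diol
Conditions: 2 M aq. H2SO4–THF (1:1), 50 °C, 0.01 M, argon
Reagents that add atoms: none
Why: Acid-catalysed hydrolysis of the methoxymethyl acetal, the catechol ketal and the silyl ether in one operation. Water is the only nucleophile and the acid has a non-nucleophilic anion, so a p-hydroxybenzyl cation that forms should be returned to the alcohol; high dilution disfavours bimolecular ether formation.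

## Compound list

1 | 2,3,4-trihydroxybenzaldehyde | O=Cc1ccc(O)c(O)c1O | starting material
2 | 5-bromo-2,3,4-trihydroxybenzaldehyde | O=Cc1cc(Br)c(O)c(O)c1O | intermediate
3 | 7-bromo-4-hydroxy-2,2-dimethyl-1,3-benzodioxole-5-carbaldehyde | O=Cc1cc(Br)c2OC(C)(C)Oc2c1O | intermediate
4 | 2-bromo-N-methoxy-N-methylacetamide | CON(C)C(=O)CBr | starting material
5 | 2-[(7-bromo-5-formyl-2,2-dimethyl-1,3-benzodioxol-4-yl)oxy]-N-methoxy-N-methylacetamide | CON(C)C(=O)COc1c(C=O)cc(Br)c2OC(C)(C)Oc12 | intermediate
6 | 2-{[7-bromo-5-(hydroxymethyl)-2,2-dimethyl-1,3-benzodioxol-4-yl]oxy}-N-methoxy-N-methylacetamide | CON(C)C(=O)COc1c(CO)cc(Br)c2OC(C)(C)Oc12 | intermediate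
7 | 2-(ArB-oxy)-N-methoxy-N-methylacetamide | CON(C)C(=O)COc1c(CO[Si](C)(C)C(C)(C)C)cc(Br)c2OC(C)(C)Oc12 | intermediate
8 | 1-(ArB-oxy)but-3-en-2-one | C=CC(=O)COc1c(CO[Si](C)(C)C(C)(C)C)cc(Br)c2OC(C)(C)Oc12 | intermediate
9 | dimethyl propanedioate (dimethyl malonate) | COC(=O)CC(=O)OC | starting material
10 | dimethyl 2-[4-(ArB-oxy)-3-oxobutyl]propanedioate | COC(=O)C(CCC(=O)COc1c(CO[Si](C)(C)C(C)(C)C)cc(Br)c2OC(C)(C)Oc12)C(=O)OC | intermediate
11 | methyl 3-(ArB-oxy)-4-hydroxy-2-oxocyclohex-3-ene-1-carboxylate (racemic, one enol tautomer) | COC(=O)C1CCC(O)=C(Oc2c(CO[Si](C)(C)C(C)(C)C)cc(Br)c3OC(C)(C)Oc23)C1=O | intermediate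
12 | methyl 3-(ArB-oxy)-4-hydroxy-2-oxo-1-(phenylselanyl)cyclohex-3-ene-1-carboxylate (racemic) | COC(=O)C1([Se]c2ccccc2)CCC(O)=C(Oc2c(CO[Si](C)(C)C(C)(C)C)cc(Br)c3OC(C)(C)Oc23)C1=O | intermediate
13 | methyl 3-(ArB-oxy)-4-hydroxy-2-oxo-1-(phenylseleninyl)cyclohex-3-ene-1-carboxylate (mixture of stereoisomers) | COC(=O)C1([Se](=O)c2ccccc2)CCC(O)=C(Oc2c(CO[Si](C)(C)C(C)(C)C)cc(Br)c3OC(C)(C)Oc23)C1=O | intermediate
14 | methyl 3-(ArB-oxy)-2,4-dihydroxybenzoate | COC(=O)c1ccc(O)c(Oc2c(CO[Si](C)(C)C(C)(C)C)cc(Br)c3OC(C)(C)Oc23)c1O | intermediate
15 | methyl 5-bromo-3-(ArB-oxy)-2,4-dihydroxybenzoate | COC(=O)c1cc(Br)c(O)c(Oc2c(CO[Si](C)(C)C(C)(C)C)cc(Br)c3OC(C)(C)Oc23)c1O | intermediate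
16 | methyl 5-bromo-3-(ArB-oxy)-2-hydroxy-4-(methoxymethoxy)benzoate | COCOc1c(Br)cc(C(=O)OC)c(O)c1Oc1c(CO[Si](C)(C)C(C)(C)C)cc(Br)c2OC(C)(C)Oc12 | intermediate
17 | methyl 5-bromo-3-(ArB-oxy)-4-(methoxymethoxy)-2-{[(trifluoromethyl)sulfonyl]oxy}benzoate | COCOc1c(Br)cc(C(=O)OC)c(OS(=O)(=O)C(F)(F)F)c1Oc1c(CO[Si](C)(C)C(C)(C)C)cc(Br)c2OC(C)(C)Oc12 | intermediate
18 | methyl 2,5-dibromo-3-(ArB-oxy)-4-(methoxymethoxy)benzoate | COCOc1c(Br)cc(C(=O)OC)c(Br)c1Oc1c(CO[Si](C)(C)C(C)(C)C)cc(Br)c2OC(C)(C)Oc12 | intermediate
19 | [2,5-dibromo-3-(ArB-oxy)-4-(methoxymethoxy)phenyl]methanol | COCOc1c(Br)cc(CO)c(Br)c1Oc1c(CO[Si](C)(C)C(C)(C)C)cc(Br)c2OC(C)(C)Oc12 | intermediate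
20 | 6-bromo-3-[2,5-dibromo-6-hydroxy-3-(hydroxymethyl)phenoxy]-4-(hydroxymethyl)benzene-1,2-diol | OCc1cc(Br)c(O)c(Oc2c(CO)cc(Br)c(O)c2O)c1Br | target

## Step count and risks

Total step count: 14. Longest linear sequence: 14 steps (1 to 20); 4 and 9 are commercial.

**Step 7 (key step).** The most likely failure is loss of enone 8 before the slower ring closure, either by a second conjugate addition from the malonate anion of 10 or by base-induced oligomerisation of the vinyl ketone. Fallback, from 7 back to 11: donor and acceptor are exchanged so that no vinyl ketone is needed. Acylation of the lithium enolate of methyl acetate by Weinreb amide 7 should give methyl 4-(ArB-oxy)-3-oxobutanoate F1. Its Michael addition to methyl acrylate (NaOMe, MeOH) gives dimethyl 2-[(ArB-oxy)acetyl]pentanedioate F2. The aryloxy-bearing γ-carbanion of F2 then closes onto the terminal ester in a Dieckmann condensation and gives 11, the same ring with the same substituents.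

**Step 12.** Insertion into the C2–O bond, which has two ortho neighbours, may be slow. Cleavage at sulfur would then return the phenol, or bromide would demethylate the ester at 100 °C. Fallback, from 16 back to 18: nitrogen replaces the C2 oxygen without any metal insertion and is then exchanged for bromine.
- Alkylation of phenol 16 with 2-bromo-2-methylpropanamide (NaH, dioxane) gives methyl 2-[(1-amino-2-methyl-1-oxopropan-2-yl)oxy]-5-bromo-3-(ArB-oxy)-4-(methoxymethoxy)benzoate F3.
- Smiles rearrangement (NaH, DMF, 90 °C), through a spiro intermediate stabilised by the ortho ester, gives methyl 5-bromo-3-(ArB-oxy)-2-[(2-hydroxy-2-methylpropanoyl)amino]-4-(methoxymethoxy)benzoate F4.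
- Hydrolysis (NaOH, aq. MeOH, reflux) gives 2-amino-5-bromo-3-(ArB-oxy)-4-(methoxymethoxy)benzoic acid F5.
- Esterification with trimethylsilyldiazomethane gives methyl 2-amino-5-bromo-3-(ArB-oxy)-4-(methoxymethoxy)benzoate F6.
- A Sandmeyer reaction (tert-butyl nitrite, CuBr2, MeCN, 0 °C to rt) gives 18.

**Step 8.** Selenium may be transferred to C3 of the diketonate, where the selenoxide has no β-hydrogen, or the electrophilic selenium by-product may attack the resorcinol as it forms. Fallback, from 8 back to 14: the leaving group for the aromatisation is brought in with the malonate.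
- Malonate 9 is sulfenylated (NaH, N-(phenylsulfanyl)succinimide) to dimethyl 2-(phenylsulfanyl)propanedioate F7.
- F7 adds to enone 8 under the conditions of step 7 to give dimethyl 2-[4-(ArB-oxy)-3-oxobutyl]-2-(phenylsulfanyl)propanedioate F8. This cannot add a second enone.
- The same Claisen closure gives methyl 3-(ArB-oxy)-4-hydroxy-2-oxo-1-(phenylsulfanyl)cyclohex-3-ene-1-carboxylate F9.
- Oxidation with NaIO4 gives methyl 3-(ArB-oxy)-4-hydroxy-2-oxo-1-(phenylsulfinyl)cyclohex-3-ene-1-carboxylate F10.
- Thermal syn-elimination of the sulfoxide (toluene, 90 °C, CaCO3) and tautomerisation give 14.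

**Step 14.** The two p-hydroxybenzyl alcohols may ionise to quinone methides during the acid treatment and be captured by another molecule, giving ethers or diarylmethanes. The catechol ketal may also resist the mild acid that the carbinols tolerate. Fallback, from 19 back to 20: the acid step is moved to a stage without ionisable carbinols.
- Bu4NF (THF) removes the silyl group and gives [2,5-dibromo-3-{[7-bromo-5-(hydroxymethyl)-2,2-dimethyl-1,3-benzodioxol-4-yl]oxy}-4-(methoxymethoxy)phenyl]methanol F11.
- Dess–Martin periodinane oxidises both carbinols to 2,5-dibromo-3-[(7-bromo-5-formyl-2,2-dimethyl-1,3-benzodioxol-4-yl)oxy]-4-(methoxymethoxy)benzaldehyde F12.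
- Aqueous CF3CO2H, as strong as needed, then cleaves ketal and acetal to 2,5-dibromo-3-(4-bromo-6-formyl-2,3-dihydroxyphenoxy)-4-hydroxybenzaldehyde F13.
- NaBH4 (THF–H2O, 0 °C, then AcOH to pH 6) reduces both aldehydes to 20 under near-neutral conditions.

**Step 6.** The released N,O-dimethylhydroxylamine may add to the enone during work-up, or the vinyl ketone may polymerise on concentration. Fallback, from 7 back to 11: the amine adduct is used as a masked enone. The Grignard addition to 7 is quenched with aq. NH4Cl without acid, so that the amine adds and 1-(ArB-oxy)-4-[methoxy(methyl)amino]butan-2-one F14 is isolated as a stable compound. Under the NaOMe conditions of step 7, F14 should release enone 8 by β-elimination at a low stationary concentration in the presence of the malonate anion, which also disfavours double addition, and go on to 11.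

## Further compounds

F1 | step 7 | methyl 4-(ArB-oxy)-3-oxobutanoate | COC(=O)CC(=O)COc1c(CO[Si](C)(C)C(C)(C)C)cc(Br)c2OC(C)(C)Oc12
F2 | step 7 | dimethyl 2-[(ArB-oxy)acetyl]pentanedioate | COC(=O)CCC(C(=O)OC)C(=O)COc1c(CO[Si](C)(C)C(C)(C)C)cc(Br)c2OC(C)(C)Oc12
F3 | step 12 | methyl 2-[(1-amino-2-methyl-1-oxopropan-2-yl)oxy]-5-bromo-3-(ArB-oxy)-4-(methoxymethoxy)benzoate | COCOc1c(Br)cc(C(=O)OC)c(OC(C)(C)C(N)=O)c1Oc1c(CO[Si](C)(C)C(C)(C)C)cc(Br)c2OC(C)(C)Oc12
F4 | step 12 | methyl 5-bromo-3-(ArB-oxy)-2-[(2-hydroxy-2-methylpropanoyl)amino]-4-(methoxymethoxy)benzoate | COCOc1c(Br)cc(C(=O)OC)c(NC(=O)C(C)(C)O)c1Oc1c(CO[Si](C)(C)C(C)(C)C)cc(Br)c2OC(C)(C)Oc12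
F5 | step 12 | 2-amino-5-bromo-3-(ArB-oxy)-4-(methoxymethoxy)benzoic acid | COCOc1c(Br)cc(C(=O)O)c(N)c1Oc1c(CO[Si](C)(C)C(C)(C)C)cc(Br)c2OC(C)(C)Oc12
F6 | step 12 | methyl 2-amino-5-bromo-3-(ArB-oxy)-4-(methoxymethoxy)benzoate | COCOc1c(Br)cc(C(=O)OC)c(N)c1Oc1c(CO[Si](C)(C)C(C)(C)C)cc(Br)c2OC(C)(C)Oc12
F7 | step 8 | dimethyl 2-(phenylsulfanyl)propanedioate | COC(=O)C(Sc1ccccc1)C(=O)OC
F8 | step 8 | dimethyl 2-[4-(ArB-oxy)-3-oxobutyl]-2-(phenylsulfanyl)propanedioate | COC(=O)C(CCC(=O)COc1c(CO[Si](C)(C)C(C)(C)C)cc(Br)c2OC(C)(C)Oc12)(Sc1ccccc1)C(=O)OC
F9 | step 8 | methyl 3-(ArB-oxy)-4-hydroxy-2-oxo-1-(phenylsulfanyl)cyclohex-3-ene-1-carboxylate (racemic) | COC(=O)C1(Sc2ccccc2)CCC(O)=C(Oc2c(CO[Si](C)(C)C(C)(C)C)cc(Br)c3OC(C)(C)Oc23)C1=O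
F10 | step 8 | methyl 3-(ArB-oxy)-4-hydroxy-2-oxo-1-(phenylsulfinyl)cyclohex-3-ene-1-carboxylate (mixture of stereoisomers) | COC(=O)C1(S(=O)c2ccccc2)CCC(O)=C(Oc2c(CO[Si](C)(C)C(C)(C)C)cc(Br)c3OC(C)(C)Oc23)C1=O
F11 | step 14 | [2,5-dibromo-3-{[7-bromo-5-(hydroxymethyl)-2,2-dimethyl-1,3-benzodioxol-4-yl]oxy}-4-(methoxymethoxy)phenyl]methanol | COCOc1c(Br)cc(CO)c(Br)c1Oc1c(CO)cc(Br)c2OC(C)(C)Oc12
F12 | step 14 | 2,5-dibromo-3-[(7-bromo-5-formyl-2,2-dimethyl-1,3-benzodioxol-4-yl)oxy]-4-(methoxymethoxy)benzaldehyde | COCOc1c(Br)cc(C=O)c(Br)c1Oc1c(C=O)cc(Br)c2OC(C)(C)Oc12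
F13 | step 14 | 2,5-dibromo-3-(4-bromo-6-formyl-2,3-dihydroxyphenoxy)-4-hydroxybenzaldehyde | O=Cc1cc(Br)c(O)c(Oc2c(C=O)cc(Br)c(O)c2O)c1Br
F14 | step 6 | 1-(ArB-oxy)-4-[methoxy(methyl)amino]butan-2-one | CON(C)CCC(=O)COc1c(CO[Si](C)(C)C(C)(C)C)cc(Br)c2OC(C)(C)Oc12
A1 | alternative 1 | 1,4,7-tribromo-3-methyl-9-oxo-9H-xanthene-5,6-diyl dimethanesulfonate | Cc1cc(Br)c2C(=O)c3cc(Br)c(OS(C)(=O)=O)c(OS(C)(=O)=O)c3Oc2c1Br
A2 | alternative 1 | 2,6,9-tribromo-7-methyl-11-oxo-11H-dibenzo[b,e][1,4]dioxepine-3,4-diyl dimethanesulfonate | Cc1cc(Br)c2OC(=O)c3cc(Br)c(OS(C)(=O)=O)c(OS(C)(=O)=O)c3Oc2c1Br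
A3 | alternative 2 | 3-methoxyfuran | COc1ccoc1
A4 | alternative 2 | methyl 2-bromo-4-methoxy-3-[(3-methoxy-3-oxoprop-1-yn-1-yl)oxy]benzoate | COC(=O)C#COc1c(Br)c(C(=O)OC)ccc1OC
A5 | alternative 2 | methyl 2-[2-bromo-6-methoxy-3-(methoxycarbonyl)phenoxy]-3-hydroxy-4-methoxybenzoate | COC(=O)c1ccc(OC)c(O)c1Oc1c(Br)c(C(=O)OC)ccc1OC
A6 | alternative 3 | methyl 2,5-dibromo-3-{[2,4-bis(trimethylsilyloxy)penta-1,3-dien-1-yl]oxy}-4-methoxybenzoate | CC(O[Si](C)(C)C)=CC(O[Si](C)(C)C)=COc1c(OC)c(Br)cc(C(=O)OC)c1Br
A7 | alternative 3 | ethyl (E)-4-ethoxy-2-oxobut-3-enoate | CCO/C=C/C(=O)C(=O)OCC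
A8 | alternative 3 | ethyl 4-acetyl-2-[2,5-dibromo-6-methoxy-3-(methoxycarbonyl)phenoxy]-3-hydroxybenzoate | CCOC(=O)c1ccc(C(C)=O)c(O)c1Oc1c(OC)c(Br)cc(C(=O)OC)c1Br
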